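**Retrosynthetic overview**
1. Target 24 ⇐ CBS reduction at C3 and acetylation of a keto lactone; the seven-membered α-methylene lactone is closed last, by carboxylic-acid opening of an (11R,12R)-epoxide at C12 with inversion.
2. C1–C15: catalytic asymmetric malonate Michael addition to a 14-membered cross-conjugated dienone; the carbocycle comes from ring-closing metathesis (C1=C2).
3. C11–C14: isopropenyl ketone → CBS reduction → Sharpless epoxidation → allyl cuprate opening → mesylate-to-epoxide closure.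
4. C5–C6 (skipped diene): carboalumination of a pentenynol silyl ether, then Pd coupling that opens the allylic lactone 4.
5. Key step: Birch dearomatisation of 4-methylanisole followed by Baeyer–Villiger ring expansion gives 4, whose ring fixes the Z-C7=C8 olefin. Ring order: arene → cyclohexenone → oxepinone (opened) → oxirane → 14-membered carbocycle → seven-membered lactone.

Assumption: the SMILES is read as (1S,3R,4E,7Z,11R,12S) in cembrane numbering (C1 = ring CH bearing C15; C16 = lactone C=O; C17 = exocyclic CH2; C18, C19, C20 = methyls on C4, C8, C12), used for atom labels below; the silyloxy carbon C3 is racemic in 5–15 (epimer mixtures from 10 on) and becomes uniform at ketone 16.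

**Step 1**
Reactants: 1 4-methylanisole
Product: 3 4-methylcyclohex-3-en-1-one, via 1-methoxy-4-methylcyclohexa-1,4-diene 2 (not isolated)
Conditions: Li, t-BuOH, NH3(l)/THF, −78 to −33 °C; NH4Cl; then (CO2H)2, THF–H2O, 20 °C
Reagents that add atoms: water, O
Why: Birch reduction leaves both donor-substituted carbons vinylic, so the arene is broken into diene 2, and the weak acid hydrolyses only the enol ether to the unconjugated enone, locking the future C7=C8 olefin as Z inside a six-membered ring.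

**Step 2**
Reactants: 3 4-methylcyclohex-3-en-1-one
Product: 4 5-methyl-4,7-dihydrooxepin-2(3H)-one
Conditions: Me3SiOOSiMe3, Me3SiOTf (10 mol%), CH2Cl2, −40 to 0 °C
Reagents that add atoms: bis(trimethylsilyl) peroxide, C[Si](C)(C)OO[Si](C)(C)C
Why: Baeyer–Villiger oxidation with the non-epoxidising silyl peroxide should insert oxygen on the side of the better-migrating allylic CH2 (C6), giving a seven-membered allylic lactone with C6 as allylic ester carbon, C11 as acyl carbon and the Z-olefin intact.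

**Step 3**
Reactants: 5 pent-1-en-4-yn-3-ol
Product: 6 tert-butyl(dimethyl)(pent-1-en-4-yn-3-yloxy)silane
Conditions: t-BuMe2SiCl, imidazole, DMF, 20 °C
Reagents that add atoms: tert-butyldimethylsilyl chloride, CC(C)(C)[Si](C)(C)Cl
Why: standard silylation masks the one hydroxyl that would otherwise compete in the directed epoxidation of step 7 and the mesylation of step 9.

**Step 4**
Reactants: 6 tert-butyl(dimethyl)(pent-1-en-4-yn-3-yloxy)silane; 4 5-methyl-4,7-dihydrooxepin-2(3H)-one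
Product: 8 (4Z,7E)-9-[(tert-butyldimethylsilyl)oxy]-4,8-dimethylundeca-4,7,10-trienoic acid, via alkenyl(dimethyl)alane 7 (not isolated)
Conditions: Me3Al, Cp2ZrCl2 (20 mol%), ClCH2CH2Cl, 0 to 20 °C; evaporate excess Me3Al; then 4, Pd(PPh3)4 (5 mol%), THF, 0 to 20 °C; dilute HCl (pH 3)
Reagents that add atoms: trimethylaluminium, C[Al](C)C
Why: Proposed new method: Negishi syn-carboalumination gives the (E)-alkenylalane with the new methyl on C4, zerovalent palladium ionises the allylic C6–O bond of lactone 4 (aluminium-assisted), and fast alkenyl transfer to the unhindered C6 terminus should outrun syn/anti isomerisation so the Z-olefin is kept and the C11 carboxylate is released; closest known reaction: Negishi Pd-catalysed coupling of alkenylalanes with neryl and geranyl acetates or chlorides.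

**Step 5**
Reactants: 8 (4Z,7E)-9-[(tert-butyldimethylsilyl)oxy]-4,8-dimethylundeca-4,7,10-trienoic acid
Product: 9 (6Z,9E)-11-[(tert-butyldimethylsilyl)oxy]-2,6,10-trimethyltrideca-1,6,9,12-tetraen-3-one
Conditions: CH2=C(CH3)Li (2.5 equiv, pre-formed), Et2O–THF, −78 to 0 °C; then H2O
Reagents that add atoms: isopropenyllithium, [Li]C(C)=C
Why: organolithium addition to the lithium carboxylate gives a stable gem-dialkoxide that collapses to the ketone only on work-up, so C12, C13 and C20 arrive as an isopropenyl ketone without over-addition.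

**Step 6**
Reactants: 9 (6Z,9E)-11-[(tert-butyldimethylsilyl)oxy]-2,6,10-trimethyltrideca-1,6,9,12-tetraen-3-one
Product: 10 (3S,6Z,9E)-11-[(tert-butyldimethylsilyl)oxy]-2,6,10-trimethyltrideca-1,6,9,12-tetraen-3-ol
Conditions: (R)-2-methyl-CBS-oxazaborolidine (20 mol%), catecholborane, toluene, −78 °C
Reagents that add atoms: none
Why: Corey–Bakshi–Shibata reduction with the isopropenyl group as the large substituent sets C11 as S under reagent control.

**Step 7**
Reactants: 10 (3S,6Z,9E)-11-[(tert-butyldimethylsilyl)oxy]-2,6,10-trimethyltrideca-1,6,9,12-tetraen-3-ol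
Product: 11 (1S,4Z,7E)-9-[(tert-butyldimethylsilyl)oxy]-4,8-dimethyl-1-[(2R)-2-methyloxiran-2-yl]undeca-4,7,10-trien-1-ol
Conditions: Ti(OiPr)4 (10 mol%), L-(+)-diisopropyl tartrate (12 mol%), t-BuOOH, 4 Å molecular sieves, CH2Cl2, −20 °C
Reagents that add atoms: tert-butyl hydroperoxide, CC(C)(C)OO
Why: Sharpless asymmetric epoxidation in the matched sense (S carbinol, L-tartrate) touches only the allylic-alcohol alkene and gives the erythro epoxy alcohol, setting C12 as R relative to C11 and raising the enantiomeric purity.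

**Step 8**
Reactants: 11 (1S,4Z,7E)-9-[(tert-butyldimethylsilyl)oxy]-4,8-dimethyl-1-[(2R)-2-methyloxiran-2-yl]undeca-4,7,10-trien-1-ol
Product: 12 (5R,6S,9Z,12E)-14-[(tert-butyldimethylsilyl)oxy]-5,9,13-trimethylhexadeca-1,9,12,15-tetraene-5,6-diol
Conditions: CH2=CHCH2MgBr (3 equiv), CuI (10 mol%), THF, −40 to 0 °C; then H2O
Reagents that add atoms: allylmagnesium bromide, C=CC[Mg]Br
Why: copper-catalysed SN2 opening of the 2,2-disubstituted oxirane at its unhindered CH2 (C13) adds C14 and C1 and leaves both stereocentres untouched, giving the anti diol.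

**Step 9**
Reactants: 12 (5R,6S,9Z,12E)-14-[(tert-butyldimethylsilyl)oxy]-5,9,13-trimethylhexadeca-1,9,12,15-tetraene-5,6-diol
Product: 14 tert-butyl({(4E,7Z)-10-[(2R,3R)-3-(but-3-en-1-yl)-3-methyloxiran-2-yl]-4,8-dimethyldeca-1,4,7-trien-3-yl}oxy)dimethylsilane, via C11 mesylate 13 (not isolated)
Conditions: MeSO2Cl (1.1 equiv), Et3N, CH2Cl2, −20 °C; then K2CO3, MeOH, 20 °C
Reagents that add atoms: none
Why: only the secondary hydroxyl is sulfonylated and the tertiary alkoxide displaces it in an intramolecular Williamson (SN2) closure, inverting C11 to R and giving the trans-trisubstituted (11R,12R)-epoxide.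

**Step 10**
Reactants: 14 tert-butyl({(4E,7Z)-10-[(2R,3R)-3-(but-3-en-1-yl)-3-methyloxiran-2-yl]-4,8-dimethyldeca-1,4,7-trien-3-yl}oxy)dimethylsilane
Product: 15 (4E,7Z)-10-[(2R,3R)-3-(but-3-en-1-yl)-3-methyloxiran-2-yl]-4,8-dimethyldeca-1,4,7-trien-3-ol
Conditions: Bu4NF, THF, 0 to 20 °C
Reagents that add atoms: none
Why: fluoride-driven desilylation frees the bis-allylic alcohol without touching the epoxide.

**Step 11**
Reactants: 15 (4E,7Z)-10-[(2R,3R)-3-(but-3-en-1-yl)-3-methyloxiran-2-yl]-4,8-dimethyldeca-1,4,7-trien-3-ol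
Product: 16 (4E,7Z)-10-[(2R,3R)-3-(but-3-en-1-yl)-3-methyloxiran-2-yl]-4,8-dimethyldeca-1,4,7-trien-3-one
Conditions: MnO2, CH2Cl2, 20 °C
Reagents that add atoms: none
Why: allylic oxidation with MnO2 acts only on the doubly allylic alcohol, erasing the racemic C3 centre and giving the vinyl ketone needed for metathesis and Michael addition.

**Step 12**
Reactants: 16 (4E,7Z)-10-[(2R,3R)-3-(but-3-en-1-yl)-3-methyloxiran-2-yl]-4,8-dimethyldeca-1,4,7-trien-3-one
Product: 17 (1R,4E,7E,10Z,14R)-1,7,11-trimethyl-15-oxabicyclo[12.1.0]pentadeca-4,7,10-trien-6-one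
Conditions: second-generation Grubbs catalyst RuCl2(=CHPh)(PCy3)(H2IMes) (5 mol%), CH2Cl2 (1 mM), 40 °C
Reagents that add atoms: none
Why: ring-closing metathesis joins the only two monosubstituted alkenes (the trisubstituted ones are inert) and closes the 14-membered carbocycle as the conjugated E-enone.

**Step 13**
Reactants: 17 (1R,4E,7E,10Z,14R)-1,7,11-trimethyl-15-oxabicyclo[12.1.0]pentadeca-4,7,10-trien-6-one; 18 diprop-2-en-1-yl propanedioate (diallyl malonate)
Product: 19 diprop-2-en-1-yl 2-[(1R,4S,7E,10Z,14R)-1,7,11-trimethyl-6-oxo-15-oxabicyclo[12.1.0]pentadeca-7,10-dien-4-yl]propanedioate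
Conditions: 9-amino-9-deoxy-epi-quinine or 9-amino-9-deoxy-epi-quinidine (20 mol%, the pseudoenantiomer that gives 19), PhCO2H (40 mol%), THF, 40 °C
Reagents that add atoms: none
Why: primary-amine (iminium) catalysed asymmetric Michael addition places the malonate on the less hindered, α-unsubstituted β-carbon C1 of the dienone, and the catalyst face selection sets C1 as S.

**Step 14**
Reactants: 19 diprop-2-en-1-yl 2-[(1R,4S,7E,10Z,14R)-1,7,11-trimethyl-6-oxo-15-oxabicyclo[12.1.0]pentadeca-7,10-dien-4-yl]propanedioate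
Product: 21 2-[(1R,4S,7E,10Z,14R)-1,7,11-trimethyl-6-oxo-15-oxabicyclo[12.1.0]pentadeca-7,10-dien-4-yl]prop-2-enoic acid, via malonic acid 20 (not isolated)
Conditions: Pd(PPh3)4 (5 mol%), Et2NH, THF, 20 °C; then aq. CH2O (37%), 20 to 45 °C
Reagents that add atoms: formaldehyde, C=O
Why: zerovalent-palladium deallylation (Tsuji–Trost allyl transfer to the amine) unmasks the malonic acid under neutral conditions, and Mannich condensation with formaldehyde followed by decarboxylative elimination gives the 2-substituted acrylic acid.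

**Step 15**
Reactants: 21 2-[(1R,4S,7E,10Z,14R)-1,7,11-trimethyl-6-oxo-15-oxabicyclo[12.1.0]pentadeca-7,10-dien-4-yl]prop-2-enoic acid
Product: 23 (1S,4E,7Z,11R,12S)-11-acetoxy-3-oxocembra-4,7,15(17)-trien-16,12-olide, via hydroxy lactone 22 (not isolated)
Conditions: (1S)-(+)-10-camphorsulfonic acid (10 mol%), CH2Cl2, 0 °C; then Ac2O, pyridine, 4-(dimethylamino)pyridine (cat.), 20 °C
Reagents that add atoms: acetic anhydride, CC(=O)OC(C)=O
Why: acid-catalysed 7-exo epoxide opening by the carboxylic acid at the tertiary carbon goes with inversion (C12 becomes S) and leaves the C11 oxygen in place (R), and this hydroxyl is acetylated in the same flask.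

**Step 16**
Reactants: 23 (1S,4E,7Z,11R,12S)-11-acetoxy-3-oxocembra-4,7,15(17)-trien-16,12-olide
Product: 24 (1S,3R,4E,7Z,11R,12S)-11-acetoxy-3-hydroxycembra-4,7,15(17)-trien-16,12-olide
Conditions: (S)-2-methyl-CBS-oxazaborolidine (50 mol%), catecholborane, toluene–CH2Cl2, −78 °C
Reagents that add atoms: none
Why: Corey–Bakshi–Shibata reduction of the α-methyl enone (alkenyl side as the large group) gives the 3R allylic alcohol under reagent control, while the α-methylene lactone and the acetate are not reduced at −78 °C.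

**Compound list**
1 | 4-methylanisole | COc1ccc(C)cc1 | starting material
2 | 1-methoxy-4-methylcyclohexa-1,4-diene | COC1=CCC(C)=CC1 | intermediate
3 | 4-methylcyclohex-3-en-1-one | CC1=CCC(=O)CC1 | intermediate
4 | 5-methyl-4,7-dihydrooxepin-2(3H)-one | O=C1CCC(C)=CCO1 | intermediate
5 | pent-1-en-4-yn-3-ol (racemic) | C=CC(O)C#C | starting material
6 | tert-butyl(dimethyl)(pent-1-en-4-yn-3-yloxy)silane (racemic) | C=CC(O[Si](C)(C)C(C)(C)C)C#C | intermediate
7 | [(1E)-3-[(tert-butyldimethylsilyl)oxy]-2-methylpenta-1,4-dien-1-yl]dimethylalumane | C=CC(O[Si](C)(C)C(C)(C)C)/C(C)=C/[Al](C)C | intermediate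
8 | (4Z,7E)-9-[(tert-butyldimethylsilyl)oxy]-4,8-dimethylundeca-4,7,10-trienoic acid | C=CC(O[Si](C)(C)C(C)(C)C)/C(C)=C/C/C=C(/C)CCC(=O)O | intermediate
9 | (6Z,9E)-11-[(tert-butyldimethylsilyl)oxy]-2,6,10-trimethyltrideca-1,6,9,12-tetraen-3-one | C=CC(O[Si](C)(C)C(C)(C)C)/C(C)=C/C/C=C(/C)CCC(=O)C(C)=C | intermediate
10 | (3S,6Z,9E)-11-[(tert-butyldimethylsilyl)oxy]-2,6,10-trimethyltrideca-1,6,9,12-tetraen-3-ol | C=CC(O[Si](C)(C)C(C)(C)C)/C(C)=C/C/C=C(/C)CC[C@H](O)C(C)=C | intermediate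
11 | (1S,4Z,7E)-9-[(tert-butyldimethylsilyl)oxy]-4,8-dimethyl-1-[(2R)-2-methyloxiran-2-yl]undeca-4,7,10-trien-1-ol | C=CC(O[Si](C)(C)C(C)(C)C)/C(C)=C/C/C=C(/C)CC[C@H](O)[C@@]1(C)CO1 | intermediate
12 | (5R,6S,9Z,12E)-14-[(tert-butyldimethylsilyl)oxy]-5,9,13-trimethylhexadeca-1,9,12,15-tetraene-5,6-diol | C=CC(O[Si](C)(C)C(C)(C)C)/C(C)=C/C/C=C(/C)CC[C@H](O)[C@](C)(O)CCC=C | intermediate
13 | (5R,6S,9Z,12E)-14-[(tert-butyldimethylsilyl)oxy]-5-hydroxy-5,9,13-trimethylhexadeca-1,9,12,15-tetraen-6-yl methanesulfonate | C=CC(O[Si](C)(C)C(C)(C)C)/C(C)=C/C/C=C(/C)CC[C@H](OS(C)(=O)=O)[C@](C)(O)CCC=C | intermediate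
14 | tert-butyl({(4E,7Z)-10-[(2R,3R)-3-(but-3-en-1-yl)-3-methyloxiran-2-yl]-4,8-dimethyldeca-1,4,7-trien-3-yl}oxy)dimethylsilane | C=CC(O[Si](C)(C)C(C)(C)C)/C(C)=C/C/C=C(/C)CC[C@H]1O[C@]1(C)CCC=C | intermediate
15 | (4E,7Z)-10-[(2R,3R)-3-(but-3-en-1-yl)-3-methyloxiran-2-yl]-4,8-dimethyldeca-1,4,7-trien-3-ol | C=CC(O)/C(C)=C/C/C=C(/C)CC[C@H]1O[C@]1(C)CCC=C | intermediate
16 | (4E,7Z)-10-[(2R,3R)-3-(but-3-en-1-yl)-3-methyloxiran-2-yl]-4,8-dimethyldeca-1,4,7-trien-3-one | C=CC(=O)/C(C)=C/C/C=C(/C)CC[C@H]1O[C@]1(C)CCC=C | intermediate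
17 | (1R,4E,7E,10Z,14R)-1,7,11-trimethyl-15-oxabicyclo[12.1.0]pentadeca-4,7,10-trien-6-one | C1/C=C/C(=O)/C(C)=C/C/C=C(/C)CC[C@H]2O[C@]2(C)C1 | intermediate
18 | diprop-2-en-1-yl propanedioate (diallyl malonate) | C=CCOC(=O)CC(=O)OCC=C | starting material
19 | diprop-2-en-1-yl 2-[(1R,4S,7E,10Z,14R)-1,7,11-trimethyl-6-oxo-15-oxabicyclo[12.1.0]pentadeca-7,10-dien-4-yl]propanedioate | C1[C@H](C(C(=O)OCC=C)C(=O)OCC=C)CC(=O)/C(C)=C/C/C=C(/C)CC[C@H]2O[C@]2(C)C1 | intermediate
20 | 2-[(1R,4S,7E,10Z,14R)-1,7,11-trimethyl-6-oxo-15-oxabicyclo[12.1.0]pentadeca-7,10-dien-4-yl]propanedioic acid | C1[C@H](C(C(=O)O)C(=O)O)CC(=O)/C(C)=C/C/C=C(/C)CC[C@H]2O[C@]2(C)C1 | intermediate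
21 | 2-[(1R,4S,7E,10Z,14R)-1,7,11-trimethyl-6-oxo-15-oxabicyclo[12.1.0]pentadeca-7,10-dien-4-yl]prop-2-enoic acid | C1[C@H](C(=C)C(=O)O)CC(=O)/C(C)=C/C/C=C(/C)CC[C@H]2O[C@]2(C)C1 | intermediate
22 | (1S,4E,7Z,11R,12S)-11-hydroxy-3-oxocembra-4,7,15(17)-trien-16,12-olide | C=C1C(=O)O[C@@]2(C)CC[C@H]1CC(=O)/C(C)=C/C/C=C(/C)CC[C@H]2O | intermediate
23 | (1S,4E,7Z,11R,12S)-11-acetoxy-3-oxocembra-4,7,15(17)-trien-16,12-olide | C=C1C(=O)O[C@@]2(C)CC[C@H]1CC(=O)/C(C)=C/C/C=C(/C)CC[C@H]2OC(C)=O | intermediate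
24 | (1S,3R,4E,7Z,11R,12S)-11-acetoxy-3-hydroxycembra-4,7,15(17)-trien-16,12-olide | C=C1C(=O)O[C@@]2(C)CC[C@H]1C[C@@H](O)/C(C)=C/C/C=C(/C)CC[C@H]2OC(C)=O | target

**Totals**
Total step count: 16. Longest linear sequence: 15 (steps 1, 2 and 4–16 from 4-methylanisole; step 3 is a one-step side branch).

**Steps most likely to fail, with fallbacks**

Step 2 (Baeyer–Villiger). Risks are migration of the plain CH2 instead of the allylic one, epoxidation, or acid-induced conjugation of 3. The fallback replaces oxygen insertion by oxidative cleavage, setting out from 3 and returning at 4. Ketone 3 is converted with Me3SiCl, NaI and Et3N in MeCN into the thermodynamic silyl dienol ether trimethyl[(4-methylcyclohexa-1,3-dien-1-yl)oxy]silane F1. Ozonolysis of its electron-rich silyloxy alkene (1 equiv O3, CH2Cl2–MeOH, −78 °C) with NaBH4 reduction of the Z-enal in the same flask gives (4Z)-6-hydroxy-4-methylhex-4-enoic acid F2. F2 is closed to 4 with 2,4,6-trichlorobenzoyl chloride, Et3N and 4-(dimethylamino)pyridine in dilute toluene.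

Step 4 (Pd-catalysed opening of the allylic lactone by the alkenylalane). Risks are sluggish ionisation of the lactone, attack of Me3Al on the lactone carbonyl, or partial Z to E scrambling. The fallback uses a classical allylic chloride, setting out from 4 and returning at 8. Lactone 4 is opened with K2CO3 in MeOH to methyl (4Z)-6-hydroxy-4-methylhex-4-enoate F3. MeSO2Cl, LiCl and 2,4,6-collidine in DMF convert it without allylic transposition into methyl (4Z)-6-chloro-4-methylhex-4-enoate F4. F4 is coupled with alane 7 (Pd(PPh3)4, THF) to methyl (4Z,7E)-9-[(tert-butyldimethylsilyl)oxy]-4,8-dimethylundeca-4,7,10-trienoate F5, and LiOH in THF–H2O gives 8.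

Step 13 (asymmetric Michael addition). Risks are slow iminium formation at the hindered dienone, modest enantioselectivity, or a second transannular Michael addition to C5. The fallback brings in C15 as an alkenyl nucleophile, setting out from 17 and returning at 21. Conjugate addition of 2-[3-(tert-butyldimethylsilyloxy)prop-1-en-2-yl]-4,4,5,5-tetramethyl-1,3,2-dioxaborolane to 17 ([RhCl(C2H4)2]2, BINAP of the enantiomer giving 1S, aq. KOH, 1,4-dioxane, 60 °C) gives (1R,4S,7E,10Z,14R)-4-{3-[(tert-butyldimethylsilyl)oxy]prop-1-en-2-yl}-1,7,11-trimethyl-15-oxabicyclo[12.1.0]pentadeca-7,10-dien-6-one F6. Bu4NF gives (1R,4S,7E,10Z,14R)-4-(3-hydroxyprop-1-en-2-yl)-1,7,11-trimethyl-15-oxabicyclo[12.1.0]pentadeca-7,10-dien-6-one F7. MnO2 gives 2-[(1R,4S,7E,10Z,14R)-1,7,11-trimethyl-6-oxo-15-oxabicyclo[12.1.0]pentadeca-7,10-dien-4-yl]prop-2-enal F8, and NaClO2, NaH2PO4 and 2-methylbut-2-ene in t-BuOH–H2O oxidise it to 21.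

**Further compounds**
F1 | step 2 | trimethyl[(4-methylcyclohexa-1,3-dien-1-yl)oxy]silane | CC1=CC=C(O[Si](C)(C)C)CC1
F2 | step 2 | (4Z)-6-hydroxy-4-methylhex-4-enoic acid | OC/C=C(/C)CCC(=O)O
F3 | step 4 | methyl (4Z)-6-hydroxy-4-methylhex-4-enoate | OC/C=C(/C)CCC(=O)OC
F4 | step 4 | methyl (4Z)-6-chloro-4-methylhex-4-enoate | ClC/C=C(/C)CCC(=O)OC
F5 | step 4 | methyl (4Z,7E)-9-[(tert-butyldimethylsilyl)oxy]-4,8-dimethylundeca-4,7,10-trienoate | C=CC(O[Si](C)(C)C(C)(C)C)/C(C)=C/C/C=C(/C)CCC(=O)OC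
F6 | step 13 | (1R,4S,7E,10Z,14R)-4-{3-[(tert-butyldimethylsilyl)oxy]prop-1-en-2-yl}-1,7,11-trimethyl-15-oxabicyclo[12.1.0]pentadeca-7,10-dien-6-one | C1[C@H](C(=C)CO[Si](C)(C)C(C)(C)C)CC(=O)/C(C)=C/C/C=C(/C)CC[C@H]2O[C@]2(C)C1
F7 | step 13 | (1R,4S,7E,10Z,14R)-4-(3-hydroxyprop-1-en-2-yl)-1,7,11-trimethyl-15-oxabicyclo[12.1.0]pentadeca-7,10-dien-6-one | C1[C@H](C(=C)CO)CC(=O)/C(C)=C/C/C=C(/C)CC[C@H]2O[C@]2(C)C1
F8 | step 13 | 2-[(1R,4S,7E,10Z,14R)-1,7,11-trimethyl-6-oxo-15-oxabicyclo[12.1.0]pentadeca-7,10-dien-4-yl]prop-2-enal | C1[C@H](C(=C)C=O)CC(=O)/C(C)=C/C/C=C(/C)CC[C@H]2O[C@]2(C)C1
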